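Do not lay one straight line through the dawn substrate readings, because the curve is not straight. Substrate fell 13 percentage points in the 32.0 min after the first reading, then 28 points in the next 50.0 min. As a reading with scatter, that is a later loss faster than the early one.

| setting | dusk | dawn | Tuesday's | Friday's | Monday's | Saturday's |
|---|---|---|---|---|---|---|
| substrate | 0.10 M | 0.10 M | 0.10 M | 0.10 M | 0.10 M | 0.10 M |
| enzyme | 0.0021 mol% | 0.011 mol% | 0.004 mol% | 0.006 mol% | 0.01 mol% | 0.015 mol% |
| remark | run made earlier | run made earlier |  |  |  |  |
| time |  |  | 3.0 h | 3.0 h | 3.0 h | 3.0 h |

- dusk (time / min: target / %, substrate / %): 8.00: 0, 97; 25.0: 2, 97; 40.0: 3, 97; 60.0: 7, 94; 90.0: 7, 92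
- dawn (time / min: target / %, substrate / %): 8.00: 4, 95; 25.0: 11, 90; 40.0: 17, 82; 60.0: 30, 69; 90.0: 46, 54

(each reading ± 1.5 percentage points)

- steps thought possible: target -> over-reaction product; substrate + enzyme -> target + enzyme
- "hardly changes" means that all values lie within two and a half points (for a concentration: within two and a half percent of the largest)

- [target] at the end for Tuesday's, Friday's, Monday's, Saturday's, in this order
- the course of these numbers from the first flask to the last (falls, then rises / rises, then falls / hardly changes / rises all the way / falls all the way)

Carry one quantity: the clearing time, the time a flask needs to use up its substrate. Take it from the dawn run by extending the late slope from its last reading: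

clearing time, dawn = 90.0 min + 54 % × 50.0 min / 28 points = 186 min

Now test whether the enzyme merely sets the clock. Dusk's last reading of 92 % should match dawn at 17.2 min, and it lies near dawn's 95 % and 90 % on either side of that time. So divide the clearing time by the loading ratio:

Monday's: 205 min
Saturday's: 137 min

Follow Saturday's in slow motion on this clock. At first the enzyme makes target from a full charge, and target is too scarce to feed the slow step. Dawn's reading of 54 % substrate comes at 66.0 min, and by then target is a large stock for the slow step to work on. Then the substrate clears, leaving 43.0 min in which target can only fall. Monday's, by contrast, reaches the end at 87.8 % of its reckoned clearing time. I therefore expect the row to climb to Monday's and then flatten or turn. The size of the loss stays open, since dawn's last two readings sum to 100 % with a scatter of 1.5 points on each.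

The forecast, which differs from this by rising to the last flask, gives 0.032 M, 0.048 M, 0.077 M and 0.093 M, rises all the way, holding that “the rate is proportional to enzyme and nearly zero order in substrate”.

The flasks end at 0.0270 M, 0.0468 M, 0.0812 M and 0.0753 M, so the row rises, then falls, turning at a loading of 0.0087 mol%.

    target → over-reaction product (k = 0.00240 min⁻¹)
    substrate + enzyme → target + enzyme, rate k2*[substrate]*[enzyme]/(1 + ([substrate]/Km2) + ([substrate]/Ksi2)^2) (0.0880 M, 15.0 mM, k = 18000 M⁻¹ min⁻¹)

Saturday's ends with 24.7 % over-reaction product, more than the 18.8 % of Monday's. Saturday's clearing time of 137 min falls short of 3.0 h, and that flask already held only 17.0 % substrate at 1.50 h. Monday's clearing time of 205 min runs past 3.0 h, yet Monday's flask held 0.012 % substrate at 3.00 h.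

The readings were generated by integration on assumed constants; the scatter is artificial.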